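## Analysis of the target

The target is a heliangolide-type germacranolide: a ten-membered carbocycle (C1–C10) with a 4Z trisubstituted olefin, trans-fused across C6–C7 to an α-methylene-γ-butyrolactone (oxygen on C6, carbonyl C12, C11=C13 exocyclic). There are six stereocentres: 3R, 6R, 7S, 8S, 9S and 10S. Five of them form one run, C6 to C10, in which H6/H7 are trans, H7/H8 are cis, and O8/O9 and O9/O10 are each anti in the extended chain, so that all three oxygens lie on one ring face. C3 is insulated from this run by the C1 ketone, the C2 methylene and the olefin. The oxygens are differentiated five ways: free allylic hydroxyl at C3, ketone at C1, free tertiary hydroxyl at C10 (quaternary, with C14), acetate at C9 and angelate at C8. Sensitive groups are the α-methylene lactone (Michael acceptor, exo-to-endo migration), the angelate (isomerises to the tiglate on activation, migrates to a free neighbouring hydroxyl), the C1/C3 β-hydroxy ketone (elimination) and the C1/C10/C9 ketol array (retro-aldol). The difficulty is to close a ten-membered ring with a Z olefin while three adjacent oxygens stay distinguishable and while the H7/H8 cis relation, which a cyclic allylmetal cannot deliver directly, is still obtained. The strategy rests on C3 being a carbinol on C4 of the Z olefin: C3–C4 is the bond of an alkenylmetal–aldehyde addition, provided the C1 carbonyl two atoms away is masked.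

## Retrosynthetic reasoning

**36 back to 31, functional-group changes only.** The C3 hydroxyl of 36 is traced to silyl ether 35, the C1 ketone of 35 to the dithiane of 34, the C9 acetate of 34 to diol 33, and the diol to acetonide 32 and its parent alcohol 31. No skeletal bond is cut; what matters is the order. C3 is silylated before the diol is freed, so that only one secondary hydroxyl is open to acetylation. The ketone is unveiled after the acetylation, so that no base-exposed intermediate carries an α,β-dihydroxy ketone that could cleave at C9–C10.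

**31 to 29, cut C3–C4.** This is the only ring bond that joins an sp2 carbon of the Z olefin to a carbinol carbon. Cutting it gives an aldehyde at C3 and a Z alkenyl iodide at C4 in one chain, 29; the forward reaction passes through alkenylchromium 30. The cut is made here and not at C5–C6 or C7–C8 because a chromium-bound alkenyl group attacks only the aldehyde and leaves the lactone, the angelate and the enoate alone. The one new stereocentre is also a secondary allylic carbinol that can be corrected by oxidation and reduction. The forward step has to keep the Z geometry, win against oligomerisation and choose one aldehyde face. C1 must be a dithiane and O9/O10 an acetonide: a free C1 ketone would make C3 a β-keto aldehyde, and a free O10 would close a lactol onto C3.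

**29 to 27, oxidation level at C3.** Aldehyde 29 comes from alcohol 28 and this from silyl ether 27. C3 therefore travels as a robust protected primary alcohol through all organometallic and acidic steps and becomes the aldehyde only one step before ring closure.

**27 to 25 and 26, cut the C8–O ester bond with inversion.** The angelate is introduced from angelic acid 26 onto carbinol 25, which has the opposite configuration at C8. This is forced by the next disconnection. It also has a benefit: the acid enters as a carboxylate nucleophile and is never activated at the acyl carbon, which is the situation in which angelates isomerise.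

**25 to 10 and 23, cut C7–C8.** This bond separates the lactone half from the polyol half and is made by allylation of aldehyde 23 with the allylzinc 24 derived from bromolactone 10. It forms the exocyclic methylene and the C7 stereocentre in one step, trans to the C6 side chain. In 24 the ring holds C6 trans to the metal-bearing methylene, so a chair transition state places H7 and H8 anti and gives the 8R carbinol 25. The target needs them syn, hence the inversion at the ester stage. Any other cut near C7 would need the lactone to be built after coupling.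

**10 back to 1, the lactone half.** The bromomethyl butenolide 10 comes from allylic alcohol 9. This arises by selenoxide elimination (through 8) from 7, the hydroxymethylation product of selenide 5 (through enolate 6), and 5 arises from saturated lactone 3 (through enolate 4). The Z alkenyl iodide of 3 is traced by an iodoethylidene Wittig disconnection of C4=C5 to aldehyde 2 and so to lactone 1, which supplies C6 from the chiral pool.

**23 back to 19, a protecting-group relay.** Aldehyde 23 needs the acetonide on O9/O10 and the carbonyl at C8, whereas the chiral-pool source carries its acetonide on O8/O9. So 23 is traced to silyl ether 22, 22 to diol 21, 21 to triol 20 and 20 to terminal acetonide 19. Direct acetonide migration is not relied on, because the wanted dioxolane is the more crowded one.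

**19 to 17 and 13, cut C1–C10; then 13 to 11 and 17 to 14.** The tertiary carbinol is disconnected next to the masked carbonyl: lithiated dithiane 18 (from 17) adds to methyl ketone 13. The C9 stereocentre of 13 directs the addition in the Felkin–Anh sense, which is the 9,10-anti relation of the target. The two-carbon arm C2–C3 is put on the dithiane before this addition (17 from alcohol 16, and 16 from 1,3-dithiane 14 through 15). Alkylating the adduct afterwards would need a carbanion next to a tertiary alkoxide. Ketone 13 comes through Weinreb amide 12 from glycerate 11.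

## Alternatives that were turned down

**Alternative 1:** The ring would be cut at C1–C10. In the forward sense LiN(SiMe3)2 and CeCl3 turn a terminal alkyne at C1 into a cerium acetylide, which adds to a methyl ketone at C10 of the same chain and gives the ten-membered enyne carbinol A1.
- For it: one step forms the ring, the C1–C10 bond and the quaternary carbinol; no sulfur is carried; the alkyne is a compact mask for the C1/C10 ketol. C3 is already fixed as an ether before ring closure, so that centre is not at stake. On this point A1 is stronger than the chosen plan.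
- Against it: four collinear atoms (C3–C2≡C1–C10) must fit into a ten-membered ring that also holds a Z olefin, so the closure is strained. The ketone is enolisable and hindered. The C10 configuration would be decided in the ring-closing event, and a tertiary carbinol cannot be repaired by oxidation and reduction. After A1 the alkyne still has to be hydrated at C1 and not C2, C12 oxidised, the lactone closed and the O8/O9 acetonide taken apart to tell angelate from acetate; this is a longer endgame than the five steps planned here.
- In exchange, the chosen plan sets C10 in an open chain (step 11) and leaves only a correctable secondary carbinol to the macrocyclisation.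

**Alternative 2:** The ring would be cut at C8–C9. A second-generation Grubbs catalyst would join vinyl groups on C7 and C10 with loss of ethylene to give diene A2, and the C8/C9 oxygens would follow by hydroxyl-directed dihydroxylation.
- For it: ring-closing metathesis tolerates the methylene lactone, the free ketone and the tertiary hydroxyl. The precursor is shorter, since C8 and C9 need no stereocentres, dithiane or acetonide. As a ring-forming event it is more dependable than a chromium-mediated closure, and that point is conceded.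
- Against it: both vinyl groups are hindered (one on a fully substituted carbinol, one next to the lactone ring fusion), and the exocyclic methylene is a competing partner. The hard part moves behind the ring: C8=C9 must be dihydroxylated on one face in the presence of C4=C5 and the methylene lactone. The resulting cis diol must then take an angelate at O8 and an acetate at O9, with acyl migration open between the two hydroxyls. The β-silyloxy ketone is also carried through every step.
- In exchange, the chosen plan has O8, O9 and O10 already differentiated before the ring is closed.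

**Alternative 3:** The ring would be cut at C5–C6. At a cathode, NiCl2·glyme with 2,2′-bipyridine would couple a C6 radical, released from an N-hydroxyphthalimide ester, with an alkenyl iodide at C5 to give macrocycle A3, whose lactone is masked as a dimethylamine adduct.
- For it: an sp2–sp3 bond next to the olefin is formed under mild, non-basic conditions. C3 and the C7–C10 centres are fixed beforehand, and the C1 ketone can be carried free, so no dithiane is needed. On these points A3 is at least as strong.
- Against it: C6, the ring-fusion carbon bearing the lactone oxygen, becomes a planar α-oxy radical, and its configuration would be decided at nickel during ring closure. A cis-lactone epimer could not be corrected. High dilution works against electrode kinetics. The Z geometry of the alkenyl partner is less secure on nickel with radicals. Masking and unmasking the methylene lactone costs two steps, and a carboxyl carbon must be built onto C6 only to be lost.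
- In exchange, the chosen plan also creates one stereocentre during closure, but it is a secondary allylic carbinol that oxidation and reduction can reset.

Key step: step 20

Assumption: locants C1–C15 are those of the germacrane skeleton of the target (C12 lactone carbonyl, C13 exocyclic methylene, C14 on C10, C15 on C4), and in the zinc allylation of step 16 the chair transition state is taken to decide the configuration at C8.

## Route

Step 1
Reactants: 1 (S)-5-(hydroxymethyl)dihydrofuran-2(3H)-one
Product: 2 (S)-5-oxotetrahydrofuran-2-carbaldehyde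
Conditions: (COCl)2, DMSO, CH2Cl2, −78 °C; Et3N, −78 → −20 °C; used crude
Reagents that add atoms: none
Why: Swern oxidation of the primary alcohol; the cold, non-aqueous procedure should leave the α-oxygenated centre (C6) untouched, and the aldehyde is used at once.

Step 2
Reactants: 2 (S)-5-oxotetrahydrofuran-2-carbaldehyde
Product: 3 (S)-5-[(Z)-2-iodoprop-1-en-1-yl]dihydrofuran-2(3H)-one
Conditions: EtPPh3I, n-BuLi, THF, 0 °C; I2, −78 °C; NaN(SiMe3)2, −78 °C; then 2, −78 → −20 °C
Reagents that add atoms: ethyltriphenylphosphonium iodide, CC[P+](c1ccccc1)(c1ccccc1)c1ccccc1.[I-]; iodine, II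
Why: Stork–Zhao-type Wittig olefination with the α-iodo ylide; the unstabilised ylide reacts under kinetic control and should place iodine cis to C6, which is the Z geometry of C4=C5 carried into the ring closure.

Step 3
Reactants: 3 (S)-5-[(Z)-2-iodoprop-1-en-1-yl]dihydrofuran-2(3H)-one
Product: 5 (5S)-5-[(Z)-2-iodoprop-1-en-1-yl]-3-(phenylselanyl)dihydrofuran-2(3H)-one (both C3 epimers), via lithium enolate 4 (not isolated)
Conditions: LiN(i-Pr)2, THF, −78 °C; PhSeBr
Reagents that add atoms: phenylselenyl bromide, Br[Se]c1ccccc1
Why: α-selenenylation of a lactone enolate; the lactone α-proton is far more acidic than any proton of the alkenyl iodide, and the configuration at the selenium-bearing carbon is irrelevant because it is destroyed in step 5.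

Step 4
Reactants: 5 (5S)-5-[(Z)-2-iodoprop-1-en-1-yl]-3-(phenylselanyl)dihydrofuran-2(3H)-one
Product: 7 (5S)-3-(hydroxymethyl)-5-[(Z)-2-iodoprop-1-en-1-yl]-3-(phenylselanyl)dihydrofuran-2(3H)-one (both C3 epimers), via lithium enolate 6 (not isolated)
Conditions: LiN(i-Pr)2, THF, −78 °C; CH2O (gas), −78 → −40 °C
Reagents that add atoms: formaldehyde, C=O
Why: aldol hydroxymethylation of the selenium-stabilised enolate with monomeric formaldehyde introduces C13 at the alcohol level.

Step 5
Reactants: 7 (5S)-3-(hydroxymethyl)-5-[(Z)-2-iodoprop-1-en-1-yl]-3-(phenylselanyl)dihydrofuran-2(3H)-one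
Product: 9 (S)-3-(hydroxymethyl)-5-[(Z)-2-iodoprop-1-en-1-yl]furan-2(5H)-one, via selenoxide 8 (not isolated)
Conditions: 30% H2O2, pyridine, CH2Cl2, 0 → 25 °C
Reagents that add atoms: none
Why: selenoxide syn-elimination; it avoids the hydroxyl-bearing carbon (an enol would result) and therefore runs into the ring to give the butenolide, and the alkenyl iodide is inert to cold peroxide.

Step 6
Reactants: 9 (S)-3-(hydroxymethyl)-5-[(Z)-2-iodoprop-1-en-1-yl]furan-2(5H)-one
Product: 10 (S)-3-(bromomethyl)-5-[(Z)-2-iodoprop-1-en-1-yl]furan-2(5H)-one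
Conditions: CBr4, PPh3, CH2Cl2, 0 °C
Reagents that add atoms: carbon tetrabromide, BrC(Br)(Br)Br
Why: Appel bromination of the primary allylic alcohol under neutral conditions, which spares the acidic γ-proton at C6.

Step 7
Reactants: 11 methyl (S)-2,2-dimethyl-1,3-dioxolane-4-carboxylate
Product: 12 (S)-N-methoxy-N,2,2-trimethyl-1,3-dioxolane-4-carboxamide
Conditions: MeNH(OMe)·HCl, i-PrMgCl, THF, −20 °C
Reagents that add atoms: N,O-dimethylhydroxylamine hydrochloride, CNOC.Cl
Why: direct aminolysis of the ester with the magnesium amide gives the Weinreb amide cold, without enolising the α-alkoxy centre (C9).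

Step 8
Reactants: 12 (S)-N-methoxy-N,2,2-trimethyl-1,3-dioxolane-4-carboxamide
Product: 13 (S)-1-(2,2-dimethyl-1,3-dioxolan-4-yl)ethan-1-one
Conditions: MeMgBr, THF, 0 °C
Reagents that add atoms: methylmagnesium bromide, C[Mg]Br
Why: Weinreb ketone synthesis; the chelated tetrahedral intermediate stops at mono-addition and delivers C10 with its methyl C14.

Step 9
Reactants: 14 1,3-dithiane
Product: 16 2-(1,3-dithian-2-yl)ethan-1-ol, via 2-lithio-1,3-dithiane 15 (not isolated)
Conditions: n-BuLi, THF, −30 °C; oxirane, −78 → 0 °C
Reagents that add atoms: oxirane, C1CO1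
Why: Corey–Seebach alkylation; opening the epoxide installs C2–C3 on the future C1 before the hindered carbinol is built.

Step 10
Reactants: 16 2-(1,3-dithian-2-yl)ethan-1-ol
Product: 17 tert-butyl[2-(1,3-dithian-2-yl)ethoxy]diphenylsilane
Conditions: TBDPSCl, imidazole, CH2Cl2, 25 °C
Reagents that add atoms: tert-butyl(chloro)diphenylsilane, CC(C)(C)[Si](Cl)(c1ccccc1)c1ccccc1
Why: silylation of the primary alcohol; this ether survives butyllithium, aqueous acetic acid and the zinc and Mitsunobu steps, and comes off with fluoride in step 18.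

Step 11
Reactants: 17 tert-butyl[2-(1,3-dithian-2-yl)ethoxy]diphenylsilane; 13 (S)-1-(2,2-dimethyl-1,3-dioxolan-4-yl)ethan-1-one
Product: 19 (1S)-1-[2-(2-{[tert-butyl(diphenyl)silyl]oxy}ethyl)-1,3-dithian-2-yl]-1-[(4S)-2,2-dimethyl-1,3-dioxolan-4-yl]ethan-1-ol, via lithiated dithiane 18 (not isolated)
Conditions: n-BuLi, THF, −30 °C, 3 h; then 13, −78 °C
Reagents that add atoms: none
Why: Corey–Seebach addition of a 2-alkyl-2-lithio-1,3-dithiane to a methyl ketone forms C1–C10. Lithium in THF does not chelate the dioxolane oxygen, so the bulky nucleophile should attack in the Felkin–Anh sense, anti to the C9–O bond, giving the 9,10-anti (10S) carbinol.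

Step 12
Reactants: 19 (1S)-1-[2-(2-{[tert-butyl(diphenyl)silyl]oxy}ethyl)-1,3-dithian-2-yl]-1-[(4S)-2,2-dimethyl-1,3-dioxolan-4-yl]ethan-1-ol
Product: 20 (2S,3S)-3-[2-(2-{[tert-butyl(diphenyl)silyl]oxy}ethyl)-1,3-dithian-2-yl]butane-1,2,3-triol
Conditions: AcOH/H2O/THF (3:1:1), 40 °C
Reagents that add atoms: none
Why: acid hydrolysis of the terminal acetonide; the dithiane and the silyl ether are stable to dilute acetic acid.

Step 13
Reactants: 20 (2S,3S)-3-[2-(2-{[tert-butyl(diphenyl)silyl]oxy}ethyl)-1,3-dithian-2-yl]butane-1,2,3-triol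
Product: 21 (2S,3S)-2-[2-(2-{[tert-butyl(diphenyl)silyl]oxy}ethyl)-1,3-dithian-2-yl]-4-[(triethylsilyl)oxy]butane-2,3-diol
Conditions: TESCl (1.05 equiv), imidazole, CH2Cl2, −78 → −40 °C
Reagents that add atoms: chlorotriethylsilane, CC[Si](Cl)(CC)CC
Why: the primary C8 hydroxyl is silylated much faster than the hindered secondary and tertiary ones, which sets O8 apart from O9 and O10.

Step 14
Reactants: 21 (2S,3S)-2-[2-(2-{[tert-butyl(diphenyl)silyl]oxy}ethyl)-1,3-dithian-2-yl]-4-[(triethylsilyl)oxy]butane-2,3-diol
Product: 22 tert-butyl{2-[2-((4S,5S)-2,2,4-trimethyl-5-{[(triethylsilyl)oxy]methyl}-1,3-dioxolan-4-yl)-1,3-dithian-2-yl]ethoxy}diphenylsilane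
Conditions: 2-methoxypropene, PPTS (cat.), CH2Cl2, 0 °C
Reagents that add atoms: 2-methoxypropene, COC(C)=C
Why: kinetic ketalisation of the only remaining 1,2-diol under aprotic, weakly acidic conditions that a primary triethylsilyl ether tolerates; the acetonide now spans O9/O10 with C8 and C1 cis on the dioxolane.

Step 15
Reactants: 22 tert-butyl{2-[2-((4S,5S)-2,2,4-trimethyl-5-{[(triethylsilyl)oxy]methyl}-1,3-dioxolan-4-yl)-1,3-dithian-2-yl]ethoxy}diphenylsilane
Product: 23 (4R,5S)-5-[2-(2-{[tert-butyl(diphenyl)silyl]oxy}ethyl)-1,3-dithian-2-yl]-2,2,5-trimethyl-1,3-dioxolane-4-carbaldehyde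
Conditions: (COCl)2, DMSO, CH2Cl2, −78 → −30 °C; Et3N
Reagents that add atoms: none
Why: Swern conditions cleave a primary triethylsilyl ether and oxidise it directly to the aldehyde, while the diphenylsilyl ether, the acetonide and the dithiane are untouched; the descriptor at C9 changes to R by priority only.

Step 16
Reactants: 10 (S)-3-(bromomethyl)-5-[(Z)-2-iodoprop-1-en-1-yl]furan-2(5H)-one; 23 (4R,5S)-5-[2-(2-{[tert-butyl(diphenyl)silyl]oxy}ethyl)-1,3-dithian-2-yl]-2,2,5-trimethyl-1,3-dioxolane-4-carbaldehyde
Product: 25 (4R,5S)-4-[(R)-{(4S,5S)-5-[2-(2-{[tert-butyl(diphenyl)silyl]oxy}ethyl)-1,3-dithian-2-yl]-2,2,5-trimethyl-1,3-dioxolan-4-yl}(hydroxy)methyl]-5-[(Z)-2-iodoprop-1-en-1-yl]-3-methylidenedihydrofuran-2(3H)-one (6S,7R,8R,9S,10S), via allylzinc bromide 24 (not isolated)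
Conditions: Zn dust, THF/sat. aq NH4Cl, 0 → 25 °C
Reagents that add atoms: none
Why: Barbier allylation; zinc inserts into the allylic C–Br bond only, and 24 adds through C7 in a Zimmerman–Traxler chair on the face anti to the C6 side chain, giving the trans lactone and the exocyclic methylene. The ring holds C6 trans to the zinc-bearing methylene, so an equatorial aldehyde residue puts H7 and H8 anti and gives the 8R carbinol; this is the C8 epimer of what the target needs and is inverted in step 17. The chair-preferred face is the anti-Felkin face of 23, so the pair is mismatched and the C8 selectivity is a stated risk.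

Step 17
Reactants: 25 the 8R carbinol of step 16; 26 angelic acid ((Z)-2-methylbut-2-enoic acid)
Product: 27 (S)-{(4S,5S)-5-[2-(2-{[tert-butyl(diphenyl)silyl]oxy}ethyl)-1,3-dithian-2-yl]-2,2,5-trimethyl-1,3-dioxolan-4-yl}{(2S,3S)-2-[(Z)-2-iodoprop-1-en-1-yl]-4-methylidene-5-oxooxolan-3-yl}methyl (Z)-2-methylbut-2-enoate
Conditions: PPh3, DIAD, toluene, 0 → 25 °C
Reagents that add atoms: none
Why: Mitsunobu esterification; angelate displaces the alkoxyphosphonium group at C8 with inversion (8R to 8S), which sets the H7/H8 cis relation and installs the ester in one step. The acid acts as a nucleophile and is never activated at its carbonyl, so the Z geometry should be retained.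

Step 18
Reactants: 27 the C8 angelate of step 17
Product: 28 (S)-{(4S,5S)-5-[2-(2-hydroxyethyl)-1,3-dithian-2-yl]-2,2,5-trimethyl-1,3-dioxolan-4-yl}{(2S,3S)-2-[(Z)-2-iodoprop-1-en-1-yl]-4-methylidene-5-oxooxolan-3-yl}methyl (Z)-2-methylbut-2-enoate
Conditions: HF·pyridine, pyridine, THF, 0 → 25 °C
Reagents that add atoms: none
Why: buffered fluoride desilylation of the primary silyl ether; the medium is non-basic, so the methylene lactone, the angelate and the acetonide should survive.

Step 19
Reactants: 28 the C3 primary alcohol of step 18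
Product: 29 (S)-{(4S,5S)-2,2,5-trimethyl-5-[2-(2-oxoethyl)-1,3-dithian-2-yl]-1,3-dioxolan-4-yl}{(2S,3S)-2-[(Z)-2-iodoprop-1-en-1-yl]-4-methylidene-5-oxooxolan-3-yl}methyl (Z)-2-methylbut-2-enoate
Conditions: SO3·pyridine, DMSO, i-Pr2NEt, CH2Cl2, 0 °C
Reagents that add atoms: none
Why: Parikh–Doering oxidation, an activated-DMSO method that does not oxidise the dithiane sulfur; the β,β-dithio aldehyde is used directly.

Step 20
Reactants: 29 the seco iodo aldehyde of step 19
Product: 31 (3R,6R,7S,8S,9S,10S)-3-hydroxy-9,10-(isopropylidenedioxy)-8-[(Z)-2-methylbut-2-enoyloxy]-1,1-(propane-1,3-diyldisulfanediyl)germacra-4Z,11(13)-dien-12,6-olide, via alkenylchromium dichloride 30 (not isolated)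
Conditions: CrCl2 (10 equiv), NiCl2 (2 mol %), DMSO/THF (3:1), 25 °C, 0.003 M, slow addition of 29
Reagents that add atoms: none
Why: Nozaki–Hiyama–Kishi reaction: divalent chromium reduces NiCl2 to zerovalent nickel, which inserts into the C4–I bond with retention of the Z geometry; transfer of the alkenyl group to trivalent chromium gives 30, which adds to the C3 aldehyde and forms C3–C4, the chromium alkoxide being the thermodynamic sink. The closest known reaction type is the NiCl2/CrCl2 macrocyclisation of formyl-substituted alkenyl iodides to medium-ring allylic alcohols. The ten-membered carbocycle closes in a 10-exo-trig mode, C4 attacking the carbonyl carbon C3. The new stereocentre C3 is under substrate control: the chain is folded by the cis-dioxolane at C9/C10, the two fully substituted carbons C1 and C10, the trans lactone and the Z olefin, and addition to the Si face of the aldehyde gives the required 3R carbinol. Chemoselectivity is intrinsic, because an alkenylchromium reagent adds to aldehydes but not to the lactone, the angelate or the enoate, and the dithiane keeps C3 from being an enolisable β-keto aldehyde. Ring closure is favoured over oligomerisation by high dilution and slow addition.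

Step 21
Reactants: 31 the macrocyclic allylic alcohol of step 20
Product: 32 the C3 tert-butyldimethylsilyl ether of 31
Conditions: TBSOTf, 2,6-lutidine, CH2Cl2, −78 °C
Reagents that add atoms: tert-butyldimethylsilyl trifluoromethanesulfonate, CC(C)(C)[Si](C)(C)OS(=O)(=O)C(F)(F)F
Why: silylation of the only free hydroxyl, so that C9 will be the sole secondary hydroxyl when the diol is freed.

Step 22
Reactants: 32 the C3 silyl ether of step 21
Product: 33 (3R,6R,7S,8S,9S,10S)-3-[(tert-butyldimethylsilyl)oxy]-9,10-dihydroxy-8-[(Z)-2-methylbut-2-enoyloxy]-1,1-(propane-1,3-diyldisulfanediyl)germacra-4Z,11(13)-dien-12,6-olide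
Conditions: AcOH/H2O (4:1), 40 °C
Reagents that add atoms: none
Why: acid hydrolysis of the crowded, ring-fused acetonide; the dithiane is acid-stable, and a hindered secondary silyl ether should outlast dilute acetic acid.

Step 23
Reactants: 33 the 9,10-diol of step 22
Product: 34 (3R,6R,7S,8S,9S,10S)-9-acetoxy-3-[(tert-butyldimethylsilyl)oxy]-10-hydroxy-8-[(Z)-2-methylbut-2-enoyloxy]-1,1-(propane-1,3-diyldisulfanediyl)germacra-4Z,11(13)-dien-12,6-olide
Conditions: Ac2O, pyridine, DMAP (cat.), CH2Cl2, 0 °C
Reagents that add atoms: acetic anhydride, CC(=O)OC(C)=O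
Why: the secondary C9 hydroxyl is acetylated while the tertiary C10 hydroxyl is not; C1 is still masked, so no ketol is exposed to base.

Step 24
Reactants: 34 the 9-acetate of step 23
Product: 35 (3R,6R,7S,8S,9S,10S)-9-acetoxy-3-[(tert-butyldimethylsilyl)oxy]-10-hydroxy-8-[(Z)-2-methylbut-2-enoyloxy]-1-oxogermacra-4Z,11(13)-dien-12,6-olide
Conditions: PhI(OCOCF3)2, MeCN/H2O (9:1), 0 °C
Reagents that add atoms: water, O
Why: oxidative dithiane hydrolysis with a hypervalent iodine reagent; it is fast, mildly acidic and does not touch the olefins, esters or silyl ether, and no free 1,2-diol is present that it could cleave.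

Step 25
Reactants: 35 the C1 ketone of step 24
Product: 36 (3R,6R,7S,8S,9S,10S)-9-acetoxy-3,10-dihydroxy-8-[(Z)-2-methylbut-2-enoyloxy]-1-oxogermacra-4Z,11(13)-dien-12,6-olide (CNP0308559.3)
Conditions: HF·pyridine, pyridine, THF, 0 → 25 °C
Reagents that add atoms: none
Why: acidic fluoride desilylation frees the C3 hydroxyl without base, so the β-hydroxy ketone is not eliminated and neither ester migrates.

## Compound list

1 | (S)-5-(hydroxymethyl)dihydrofuran-2(3H)-one | OC[C@@H]1CCC(=O)O1 | starting material
2 | (S)-5-oxotetrahydrofuran-2-carbaldehyde | O=C[C@@H]1CCC(=O)O1 | intermediate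
3 | (S)-5-[(Z)-2-iodoprop-1-en-1-yl]dihydrofuran-2(3H)-one | C/C(I)=C/[C@@H]1CCC(=O)O1 | intermediate
4 | lithium (S)-5-[(Z)-2-iodoprop-1-en-1-yl]-4,5-dihydrofuran-2-olate | C/C(I)=C/[C@@H]1CC=C(O[Li])O1 | intermediate (not isolated)
5 | (5S)-5-[(Z)-2-iodoprop-1-en-1-yl]-3-(phenylselanyl)dihydrofuran-2(3H)-one | C/C(I)=C/[C@@H]1CC([Se]c2ccccc2)C(=O)O1 | intermediate
6 | lithium (S)-5-[(Z)-2-iodoprop-1-en-1-yl]-3-(phenylselanyl)-4,5-dihydrofuran-2-olate | C/C(I)=C/[C@@H]1CC([Se]c2ccccc2)=C(O[Li])O1 | intermediate (not isolated)
7 | (5S)-3-(hydroxymethyl)-5-[(Z)-2-iodoprop-1-en-1-yl]-3-(phenylselanyl)dihydrofuran-2(3H)-one | C/C(I)=C/[C@@H]1CC(CO)([Se]c2ccccc2)C(=O)O1 | intermediate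
8 | (5S)-3-(hydroxymethyl)-5-[(Z)-2-iodoprop-1-en-1-yl]-3-(phenylseleninyl)dihydrofuran-2(3H)-one | C/C(I)=C/[C@@H]1CC(CO)([Se](=O)c2ccccc2)C(=O)O1 | intermediate (not isolated)
9 | (S)-3-(hydroxymethyl)-5-[(Z)-2-iodoprop-1-en-1-yl]furan-2(5H)-one | C/C(I)=C/[C@@H]1C=C(CO)C(=O)O1 | intermediate
10 | (S)-3-(bromomethyl)-5-[(Z)-2-iodoprop-1-en-1-yl]furan-2(5H)-one | C/C(I)=C/[C@@H]1C=C(CBr)C(=O)O1 | intermediate
11 | methyl (S)-2,2-dimethyl-1,3-dioxolane-4-carboxylate | COC(=O)[C@@H]1COC(C)(C)O1 | starting material
12 | (S)-N-methoxy-N,2,2-trimethyl-1,3-dioxolane-4-carboxamide | CON(C)C(=O)[C@@H]1COC(C)(C)O1 | intermediate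
13 | (S)-1-(2,2-dimethyl-1,3-dioxolan-4-yl)ethan-1-one | CC(=O)[C@@H]1COC(C)(C)O1 | intermediate
14 | 1,3-dithiane | C1CSCSC1 | starting material
15 | 2-lithio-1,3-dithiane | [Li]C1SCCCS1 | intermediate (not isolated)
16 | 2-(1,3-dithian-2-yl)ethan-1-ol | OCCC1SCCCS1 | intermediate
17 | tert-butyl[2-(1,3-dithian-2-yl)ethoxy]diphenylsilane | CC(C)(C)[Si](OCCC1SCCCS1)(c1ccccc1)c1ccccc1 | intermediate
18 | tert-butyl[2-(2-lithio-1,3-dithian-2-yl)ethoxy]diphenylsilane | [Li]C1(CCO[Si](c2ccccc2)(c2ccccc2)C(C)(C)C)SCCCS1 | intermediate (not isolated)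
19 | (1S)-1-[2-(2-{[tert-butyl(diphenyl)silyl]oxy}ethyl)-1,3-dithian-2-yl]-1-[(4S)-2,2-dimethyl-1,3-dioxolan-4-yl]ethan-1-ol | CC(C)(C)[Si](OCCC1(SCCCS1)[C@@](C)(O)[C@@H]1COC(C)(C)O1)(c1ccccc1)c1ccccc1 | intermediate
20 | (2S,3S)-3-[2-(2-{[tert-butyl(diphenyl)silyl]oxy}ethyl)-1,3-dithian-2-yl]butane-1,2,3-triol | CC(C)(C)[Si](OCCC1(SCCCS1)[C@@](C)(O)[C@@H](O)CO)(c1ccccc1)c1ccccc1 | intermediate
21 | (2S,3S)-2-[2-(2-{[tert-butyl(diphenyl)silyl]oxy}ethyl)-1,3-dithian-2-yl]-4-[(triethylsilyl)oxy]butane-2,3-diol | CC(C)(C)[Si](OCCC1(SCCCS1)[C@@](C)(O)[C@@H](O)CO[Si](CC)(CC)CC)(c1ccccc1)c1ccccc1 | intermediate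
22 | tert-butyl{2-[2-((4S,5S)-2,2,4-trimethyl-5-{[(triethylsilyl)oxy]methyl}-1,3-dioxolan-4-yl)-1,3-dithian-2-yl]ethoxy}diphenylsilane | CC(C)(C)[Si](OCCC1(SCCCS1)[C@@]1(C)OC(C)(C)O[C@H]1CO[Si](CC)(CC)CC)(c1ccccc1)c1ccccc1 | intermediate
23 | (4R,5S)-5-[2-(2-{[tert-butyl(diphenyl)silyl]oxy}ethyl)-1,3-dithian-2-yl]-2,2,5-trimethyl-1,3-dioxolane-4-carbaldehyde | CC(C)(C)[Si](OCCC1(SCCCS1)[C@@]1(C)OC(C)(C)O[C@H]1C=O)(c1ccccc1)c1ccccc1 | intermediate
24 | bromo{[(S)-5-[(Z)-2-iodoprop-1-en-1-yl]-2-oxo-2,5-dihydrofuran-3-yl]methyl}zinc | C/C(I)=C/[C@@H]1C=C(C[Zn]Br)C(=O)O1 | intermediate (not isolated)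
25 | (4R,5S)-4-[(R)-{(4S,5S)-5-[2-(2-{[tert-butyl(diphenyl)silyl]oxy}ethyl)-1,3-dithian-2-yl]-2,2,5-trimethyl-1,3-dioxolan-4-yl}(hydroxy)methyl]-5-[(Z)-2-iodoprop-1-en-1-yl]-3-methylidenedihydrofuran-2(3H)-one | C=C1C(=O)O[C@H](/C=C(/C)I)[C@H]1[C@@H](O)[C@@H]2OC(C)(C)O[C@]2(C)C2(CCO[Si](c3ccccc3)(c3ccccc3)C(C)(C)C)SCCCS2 | intermediate
26 | angelic acid, (Z)-2-methylbut-2-enoic acid | C/C=C(/C)C(=O)O | starting material
27 | (S)-{(4S,5S)-5-[2-(2-{[tert-butyl(diphenyl)silyl]oxy}ethyl)-1,3-dithian-2-yl]-2,2,5-trimethyl-1,3-dioxolan-4-yl}{(2S,3S)-2-[(Z)-2-iodoprop-1-en-1-yl]-4-methylidene-5-oxooxolan-3-yl}methyl (Z)-2-methylbut-2-enoate | C=C1C(=O)O[C@H](/C=C(/C)I)[C@H]1[C@H](OC(=O)/C(C)=C\C)[C@@H]2OC(C)(C)O[C@]2(C)C2(CCO[Si](c3ccccc3)(c3ccccc3)C(C)(C)C)SCCCS2 | intermediate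
28 | (S)-{(4S,5S)-5-[2-(2-hydroxyethyl)-1,3-dithian-2-yl]-2,2,5-trimethyl-1,3-dioxolan-4-yl}{(2S,3S)-2-[(Z)-2-iodoprop-1-en-1-yl]-4-methylidene-5-oxooxolan-3-yl}methyl (Z)-2-methylbut-2-enoate | C=C1C(=O)O[C@H](/C=C(/C)I)[C@H]1[C@H](OC(=O)/C(C)=C\C)[C@@H]2OC(C)(C)O[C@]2(C)C2(CCO)SCCCS2 | intermediate
29 | (S)-{(4S,5S)-2,2,5-trimethyl-5-[2-(2-oxoethyl)-1,3-dithian-2-yl]-1,3-dioxolan-4-yl}{(2S,3S)-2-[(Z)-2-iodoprop-1-en-1-yl]-4-methylidene-5-oxooxolan-3-yl}methyl (Z)-2-methylbut-2-enoate | C=C1C(=O)O[C@H](/C=C(/C)I)[C@H]1[C@H](OC(=O)/C(C)=C\C)[C@@H]2OC(C)(C)O[C@]2(C)C2(CC=O)SCCCS2 | intermediate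
30 | C4 dichlorochromium derivative of 29 (iodine replaced by CrCl2, Z geometry retained) | C=C1C(=O)O[C@H](/C=C(/C)[Cr](Cl)Cl)[C@H]1[C@H](OC(=O)/C(C)=C\C)[C@@H]2OC(C)(C)O[C@]2(C)C2(CC=O)SCCCS2 | intermediate (not isolated)
31 | (3R,6R,7S,8S,9S,10S)-3-hydroxy-9,10-(isopropylidenedioxy)-8-[(Z)-2-methylbut-2-enoyloxy]-1,1-(propane-1,3-diyldisulfanediyl)germacra-4Z,11(13)-dien-12,6-olide | C=C1C(=O)O[C@@H]2/C=C(/C)[C@H](O)CC4(SCCCS4)[C@@]3(C)OC(C)(C)O[C@H]3[C@@H](OC(=O)/C(C)=C\C)[C@@H]12 | intermediate
32 | C3 tert-butyldimethylsilyl ether of 31 | C=C1C(=O)O[C@@H]2/C=C(/C)[C@H](O[Si](C)(C)C(C)(C)C)CC4(SCCCS4)[C@@]3(C)OC(C)(C)O[C@H]3[C@@H](OC(=O)/C(C)=C\C)[C@@H]12 | intermediate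
33 | (3R,6R,7S,8S,9S,10S)-3-[(tert-butyldimethylsilyl)oxy]-9,10-dihydroxy-8-[(Z)-2-methylbut-2-enoyloxy]-1,1-(propane-1,3-diyldisulfanediyl)germacra-4Z,11(13)-dien-12,6-olide | C=C1C(=O)O[C@@H]2/C=C(/C)[C@H](O[Si](C)(C)C(C)(C)C)CC3(SCCCS3)[C@@](C)(O)[C@@H](O)[C@@H](OC(=O)/C(C)=C\C)[C@@H]12 | intermediate
34 | (3R,6R,7S,8S,9S,10S)-9-acetoxy-3-[(tert-butyldimethylsilyl)oxy]-10-hydroxy-8-[(Z)-2-methylbut-2-enoyloxy]-1,1-(propane-1,3-diyldisulfanediyl)germacra-4Z,11(13)-dien-12,6-olide | C=C1C(=O)O[C@@H]2/C=C(/C)[C@H](O[Si](C)(C)C(C)(C)C)CC3(SCCCS3)[C@@](C)(O)[C@@H](OC(C)=O)[C@@H](OC(=O)/C(C)=C\C)[C@@H]12 | intermediate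
35 | (3R,6R,7S,8S,9S,10S)-9-acetoxy-3-[(tert-butyldimethylsilyl)oxy]-10-hydroxy-8-[(Z)-2-methylbut-2-enoyloxy]-1-oxogermacra-4Z,11(13)-dien-12,6-olide | C=C1C(=O)O[C@@H]2/C=C(/C)[C@H](O[Si](C)(C)C(C)(C)C)CC(=O)[C@@](C)(O)[C@@H](OC(C)=O)[C@@H](OC(=O)/C(C)=C\C)[C@@H]12 | intermediate
36 | (3R,6R,7S,8S,9S,10S)-9-acetoxy-3,10-dihydroxy-8-[(Z)-2-methylbut-2-enoyloxy]-1-oxogermacra-4Z,11(13)-dien-12,6-olide (CNP0308559.3) | C=C1C(=O)O[C@@H]2/C=C(/C)[C@H](O)CC(=O)[C@@](C)(O)[C@@H](OC(C)=O)[C@@H](OC(=O)/C(C)=C\C)[C@@H]12 | target

## Step count and least certain steps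

Total: 25 steps. Longest linear sequence: 17 steps (from 11 through steps 7, 8, 11–25, or equally from 14 through steps 9–25). The lactone half (steps 1–6) and the dithiane arm (steps 9–10) are made in parallel.

**Step 20 (key step).** Three processes can defeat it. Intermolecular coupling can outrun ring closure if the folded conformer is poorly populated. The alkenyl–metal bond can be protonated, which removes the iodide without ring formation. The aldehyde can be attacked on its Re face, which gives the 3S epimer, because nothing closer than the ring conformation selects the face. Coordination of the dithiane sulfur to nickel may also slow turnover. The fallback accepts whichever carbinol forms. It sets out from 29. The epimeric alcohol from the same cyclisation, the 3S epimer of 31 F1, is oxidised alone or in mixture with 31 by MnO2 in CH2Cl2 to the macrocyclic C3 enone F2. F2 is then reduced under reagent control with (S)-2-methyl-CBS-oxazaborolidine and catecholborane; the alkenyl group acts as the large substituent, which should give the 3R alcohol. The route is rejoined at 31.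

**Step 16.** The chair-controlled face of the aldehyde is its anti-Felkin face, so the selectivity at C8 may erode, and some attack syn to the C6 side chain is also possible. The fallback makes both C8 epimers useful. It sets out from 10 and 23. The minor or competing carbinol, the 8S epimer of 25 F3, is separated and esterified with retention: angelic acid 26 is turned into its mixed anhydride with 2,4,6-trichlorobenzoyl chloride and Et3N, and F3 is added in toluene at 80 °C (Yamaguchi protocol, known to preserve the angelate geometry). This gives the same ester 27, where the route is rejoined.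

**Step 17.** Substitution at C8 is hindered on both sides. The alkoxyphosphonium ion may fail to be displaced, may give ester with retention through an acyloxyphosphonium path, or may eliminate towards C7. The fallback separates activation from displacement. It sets out from 25, which is converted with SO2Cl2 and imidazole in CH2Cl2 (−40 → 0 °C) into the C8 imidazole-1-sulfonate of 25 F4. F4 is displaced with cesium angelate (from 26 and Cs2CO3) and 18-crown-6 in toluene at 80 °C, an SN2 process with inversion, and the route is rejoined at 27.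

**Step 11.** The lithiated dithiane is a hindered base as well as a nucleophile. Enolisation of the methyl ketone (with loss of configuration at C9) and incomplete Felkin–Anh control at the new quaternary centre are the likely failures. The fallback reverses the order of bond formation. It sets out from 12 and 17: lithiated dithiane 18 is acylated by Weinreb amide 12 to the acyl dithiane ketone F5, which cannot enolise towards C1. MeMgBr is then added in CH2Cl2/Et2O at −78 °C under chelation control through the C9 oxygen, which leads to the same 10S carbinol, and the route is rejoined at 19.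

**Step 2.** The α-iodo ylide is basic and thermally fragile. Low conversion, loss of iodine from the ylide (giving the iodine-free olefin) and epimerisation of the α-oxygenated aldehyde are the usual failures. The fallback builds the haloalkene stepwise. It sets out from 2, which is converted with CBr4 and PPh3 into the 1,1-dibromoalkene F6. The bromine trans to the lactone is replaced selectively by methyl (MeZnCl, Pd(PPh3)4, THF, Negishi coupling) to give the Z bromoalkene F7. Copper-catalysed halogen exchange (CuI, NaI, N,N′-dimethylethylenediamine, dioxane, 110 °C) then gives the iodide with retention, and the route is rejoined at 3.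

**Step 22.** The acid that opens the acetonide may also cleave the C3 silyl ether, which would leave two secondary hydroxyls for step 23, and the freed C9 hydroxyl can accept the neighbouring angelate by acyl shift on long exposure. The fallback changes the order so that no silyl ether meets acid. It sets out from 31, whose acetonide is hydrolysed first (AcOH/H2O, 40 °C) to the 3,9,10-triol F8. The less hindered allylic C3 hydroxyl of F8 is then silylated selectively (TBSCl, imidazole, DMF, 0 °C), and the route is rejoined at 33.

## Further compounds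

F1 | step 20 | 3S epimer of 31 | C=C1C(=O)O[C@@H]2/C=C(/C)[C@@H](O)CC4(SCCCS4)[C@@]3(C)OC(C)(C)O[C@H]3[C@@H](OC(=O)/C(C)=C\C)[C@@H]12
F2 | step 20 | macrocyclic C3 enone, (6R,7S,8S,9S,10S)-9,10-(isopropylidenedioxy)-8-[(Z)-2-methylbut-2-enoyloxy]-3-oxo-1,1-(propane-1,3-diyldisulfanediyl)germacra-4Z,11(13)-dien-12,6-olide | C=C1C(=O)O[C@@H]2/C=C(/C)C(=O)CC4(SCCCS4)[C@@]3(C)OC(C)(C)O[C@H]3[C@@H](OC(=O)/C(C)=C\C)[C@@H]12
F3 | step 16 | 8S epimer of 25 (6S,7R,8S,9S,10S) | C=C1C(=O)O[C@H](/C=C(/C)I)[C@H]1[C@H](O)[C@@H]2OC(C)(C)O[C@]2(C)C2(CCO[Si](c3ccccc3)(c3ccccc3)C(C)(C)C)SCCCS2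
F4 | step 17 | C8 imidazole-1-sulfonate of 25 | C=C1C(=O)O[C@H](/C=C(/C)I)[C@H]1[C@@H](OS(=O)(=O)n3ccnc3)[C@@H]2OC(C)(C)O[C@]2(C)C2(CCO[Si](c3ccccc3)(c3ccccc3)C(C)(C)C)SCCCS2
F5 | step 11 | [2-(2-{[tert-butyl(diphenyl)silyl]oxy}ethyl)-1,3-dithian-2-yl][(4S)-2,2-dimethyl-1,3-dioxolan-4-yl]methanone | CC(C)(C)[Si](OCCC1(SCCCS1)C(=O)[C@@H]1COC(C)(C)O1)(c1ccccc1)c1ccccc1
F6 | step 2 | (S)-5-(2,2-dibromoethenyl)dihydrofuran-2(3H)-one | BrC(Br)=C[C@@H]1CCC(=O)O1
F7 | step 2 | (S)-5-[(Z)-2-bromoprop-1-en-1-yl]dihydrofuran-2(3H)-one | C/C(Br)=C/[C@@H]1CCC(=O)O1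
F8 | step 22 | (3R,6R,7S,8S,9S,10S)-3,9,10-trihydroxy-8-[(Z)-2-methylbut-2-enoyloxy]-1,1-(propane-1,3-diyldisulfanediyl)germacra-4Z,11(13)-dien-12,6-olide | C=C1C(=O)O[C@@H]2/C=C(/C)[C@H](O)CC3(SCCCS3)[C@@](C)(O)[C@@H](O)[C@@H](OC(=O)/C(C)=C\C)[C@@H]12
A1 | alternative 1 | ten-membered 4-en-1-yne tertiary carbinol with O8/O9 acetonide, C3 p-methoxybenzyl ether and two silyl ethers | C=C(CO[Si](C)(C)C(C)(C)C)[C@H]1[C@H](O[Si](C)(C)C(C)(C)C)/C=C(/C)[C@H](OCc2ccc(OC)cc2)C#C[C@@](C)(O)[C@H]2OC(C)(C)O[C@H]21
A2 | alternative 2 | ten-membered 4,8-diene lactone with free C10 hydroxyl and C3 silyl ether | C=C1C(=O)O[C@@H]2/C=C(/C)[C@H](O[Si](C)(C)C(C)(C)C)CC(=O)[C@@](C)(O)/C=C\[C@@H]12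
A3 | alternative 3 | macrocycle with dimethylamine-masked trans lactone, C3 silyl ether and O9/O10 acetonide | CN(C)C[C@@H]1C(=O)O[C@@H]2/C=C(/C)[C@H](O[Si](C)(C)C(C)(C)C)CC(=O)[C@@]3(C)OC(C)(C)O[C@H]3[C@@H](OC(=O)/C(C)=C\C)[C@@H]12
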